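**Retrosynthetic overview**
1. The strategy rests on the benzene ring of the benzofuran: C4(OMe)–C5(H)–C6(aryl)–C7(OMe) are the four carbons of a cyclobutenone, and C7a/C3a are the α- and β-carbons of a furan that already carries the C3 methyl and the C2 side chain.
2. Key disconnection: the C3a–C4 bond and the benzene ring, by thermal ring expansion of 3-aryl-4-furyl-4-methoxycyclobutenone 16 (the 4-hydroxycyclobutenone with its carbinol oxygen already carrying the future C7 methyl).
3. 16 comes from semisquarate 9 by two carbonyl additions: the furyllithium at the ketone carbonyl (then O-methylation), and the aryllithium at the remaining vinylogous-ester carbonyl followed by acid 1,3-transposition. This places aryl next to the oxygenated carbon and H next to C=O by constitution, without a regiochemical choice.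
4. The furan comes from furan-3-ylmethanol by Johnson–Claisen rearrangement; the acetate arm is reduced and silylated so that it survives lithiation.
5. Ring order: furan (bought), cyclobutenone (from squarate), benzene (key step). End game: O-methylation, desilylation, oxidation, esterification, hydrogenolysis.

Key step: step 7

Remark: the target has no stereocentre, so no enantiocontrol is needed; the cyclobutenone intermediates are racemic and their stereocentre is erased in step 7.

**Route**

Step 1
Reactants: 1 furan-3-ylmethanol; 2 trimethyl orthoacetate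
Product: 4 methyl 2-(3-methylfuran-2-yl)acetate, via methylidene-dihydrofuran ester 3 (not isolated)
Conditions: EtCO2H (cat.), xylene, 140 °C, MeOH distilled off
Reagents that add atoms: none
Why: Johnson–Claisen rearrangement of the mixed ketene acetal across the furan C2=C3 bond puts the acetate arm on C2, and the exocyclic methylene intermediate 3 should tautomerise to the aromatic 3-methylfuran.

Step 2
Reactants: 4 methyl 2-(3-methylfuran-2-yl)acetate
Product: 5 2-(3-methylfuran-2-yl)ethan-1-ol
Conditions: LiAlH4, Et2O, 0 °C; Fieser work-up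
Reagents that add atoms: none
Why: Standard hydride reduction of an ester to the primary alcohol, which the furan tolerates.

Step 3
Reactants: 5 2-(3-methylfuran-2-yl)ethan-1-ol
Product: 6 tert-butyl(dimethyl)[2-(3-methylfuran-2-yl)ethoxy]silane
Conditions: TBSCl, imidazole, DMF, rt
Reagents that add atoms: tert-butyldimethylsilyl chloride, CC(C)(C)[Si](C)(C)Cl
Why: Imidazole-promoted silylation of a primary alcohol gives an ether that is stable to n-BuLi and to neutral thermolysis.

Step 4
Reactants: 7 diisopropyl squarate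
Product: 9 3-(propan-2-yloxy)cyclobut-3-ene-1,2-dione, via hydroxycyclobutenone 8 (not isolated)
Conditions: LiAlH(OtBu)3, THF, −78 to −20 °C; aq. work-up; then conc. HCl (cat.), CH2Cl2, rt
Reagents that add atoms: water, O
Why: Mono 1,2-reduction of one squarate carbonyl, then acid-promoted ionisation of the allylic carbinol and hydrolysis of the resulting alkoxy-stabilised cation (allylic transposition with loss of isopropanol), should give the semisquarate.

Step 5
Reactants: 6 tert-butyl(dimethyl)[2-(3-methylfuran-2-yl)ethoxy]silane; 9 3-(propan-2-yloxy)cyclobut-3-ene-1,2-dione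
Product: 12 4-{5-[2-(tert-butyldimethylsilyloxy)ethyl]-4-methylfuran-2-yl}-4-methoxy-3-(propan-2-yloxy)cyclobut-2-en-1-one (racemic), via furyllithium 10 (not isolated), via lithium alkoxide 11 (not isolated)
Conditions: n-BuLi, THF, 0 °C; cannulate into 9, THF, −78 °C; MeOTf, −78 to 0 °C
Reagents that add atoms: methyl trifluoromethanesulfonate, COS(=O)(=O)C(F)(F)F
Why: α-Lithiation of the furan at its only free α-position, 1,2-addition to the more electrophilic ketone carbonyl of 9 (the one flanked by the alkoxy-bearing carbon, not the vinylogous-ester carbonyl) and O-alkylation of the lithium alkoxide with methyl triflate should give the methyl ether with the vinylogous ester intact.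

Step 6
Reactants: 13 1-(benzyloxy)-4-bromobenzene; 12 4-{5-[2-(tert-butyldimethylsilyloxy)ethyl]-4-methylfuran-2-yl}-4-methoxy-3-(propan-2-yloxy)cyclobut-2-en-1-one
Product: 16 3-[4-(benzyloxy)phenyl]-4-{5-[2-(tert-butyldimethylsilyloxy)ethyl]-4-methylfuran-2-yl}-4-methoxycyclobut-2-en-1-one (racemic), via aryllithium 14 (not isolated), via tertiary carbinol 15 (not isolated)
Conditions: 13, n-BuLi, THF, −78 °C; add 12, −78 °C; then 1 M HCl, THF, 0 °C (brief)
Reagents that add atoms: water, O
Why: Bromine–lithium exchange gives 14, which adds 1,2 to the only carbonyl of 12; acid ionises the benzylic, allylic carbinol 15 to an alkoxy-stabilised cation that water captures at the isopropoxy carbon (Stork–Danheiser-type 1,3-carbonyl transposition), so the aryl group ends up next to the methoxy-bearing carbon and H next to the new C=O.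

Step 7
Reactants: 16 3-[4-(benzyloxy)phenyl]-4-{5-[2-(tert-butyldimethylsilyloxy)ethyl]-4-methylfuran-2-yl}-4-methoxycyclobut-2-en-1-one
Product: 19 6-[4-(benzyloxy)phenyl]-2-[2-(tert-butyldimethylsilyloxy)ethyl]-7-methoxy-3-methyl-1-benzofuran-4-ol, via dienylketene 17 (not isolated), via cyclohexadienone 18 (not isolated)
Conditions: degassed p-xylene (0.02 M), 135 °C, Ar
Reagents that add atoms: none
Why: Heating opens the cyclobutenone by conrotatory 4π electrocyclic cleavage of the C1–C4 bond to dienylketene 17, whose ketene carbon closes on the free furan β-carbon in a disrotatory 6π electrocyclisation (forming C3a–C4) to give cyclohexadienone 18, and a proton shift from C3a to oxygen aromatises it to 19. The closest known reaction type is the Moore rearrangement of 4-aryl- and 4-heteroaryl-4-hydroxy- or 4-alkoxycyclobutenones to hydroquinones and their monoethers. The one ring formed, the benzene ring, closes by 6π electrocyclisation of the furan C2=C3 bond, the enol-ether C=C bond and the ketene C=C bond. No stereocentre is created and the racemic centre of 16 is erased. The step needs torquoselectivity and correct substituent placement: the methoxy donor rotates outward, which puts the furyl group cis to the ketene, and the constitution of 16 fixes C4(OMe) as C7, C3(aryl) as C6, C2(H) as C5 and C1 as C4, with only one furan β-position next to the point of attachment. The O-methyl group also blocks lactonisation of the ketene to a butenolide and should deliver a monophenol instead of an air-sensitive hydroquinone.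

Step 8
Reactants: 19 6-[4-(benzyloxy)phenyl]-2-[2-(tert-butyldimethylsilyloxy)ethyl]-7-methoxy-3-methyl-1-benzofuran-4-ol
Product: 20 {2-[6-(4-(benzyloxy)phenyl)-4,7-dimethoxy-3-methyl-1-benzofuran-2-yl]ethoxy}(tert-butyl)dimethylsilane
Conditions: MeI, K2CO3, acetone, reflux, Ar
Reagents that add atoms: iodomethane, CI
Why: Williamson methylation of the single phenol completes the 4,7-dimethoxy pattern.

Step 9
Reactants: 20 {2-[6-(4-(benzyloxy)phenyl)-4,7-dimethoxy-3-methyl-1-benzofuran-2-yl]ethoxy}(tert-butyl)dimethylsilane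
Product: 21 2-{6-[4-(benzyloxy)phenyl]-4,7-dimethoxy-3-methyl-1-benzofuran-2-yl}ethan-1-ol
Conditions: TBAF, THF, 0 °C to rt
Reagents that add atoms: none
Why: Fluoride-mediated desilylation frees the primary alcohol without touching the benzyl or methyl ethers.

Step 10
Reactants: 21 2-{6-[4-(benzyloxy)phenyl]-4,7-dimethoxy-3-methyl-1-benzofuran-2-yl}ethan-1-ol
Product: 23 2-{6-[4-(benzyloxy)phenyl]-4,7-dimethoxy-3-methyl-1-benzofuran-2-yl}acetic acid, via aldehyde 22 (not isolated)
Conditions: TEMPO (cat.), PhI(OAc)2, MeCN/H2O, rt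
Reagents that add atoms: water, O
Why: Oxoammonium-mediated (TEMPO/PhI(OAc)2) oxidation takes the primary alcohol through the aldehyde hydrate to the acid under mild, metal-free conditions that should spare the dimethoxybenzofuran.

Step 11
Reactants: 23 2-{6-[4-(benzyloxy)phenyl]-4,7-dimethoxy-3-methyl-1-benzofuran-2-yl}acetic acid
Product: 24 methyl 2-{6-[4-(benzyloxy)phenyl]-4,7-dimethoxy-3-methyl-1-benzofuran-2-yl}acetate
Conditions: MeOH, H2SO4 (cat.), 50 °C
Reagents that add atoms: methanol, CO
Why: Fischer esterification of an unhindered arylacetic acid; the benzyl and aryl methyl ethers are stable to catalytic acid in methanol.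

Step 12
Reactants: 24 methyl 2-{6-[4-(benzyloxy)phenyl]-4,7-dimethoxy-3-methyl-1-benzofuran-2-yl}acetate
Product: 25 phenylcandilide B, methyl 2-[6-(4-hydroxyphenyl)-4,7-dimethoxy-3-methyl-1-benzofuran-2-yl]acetate
Conditions: H2 (1 atm), 10% Pd/C, EtOAc/MeOH, rt
Reagents that add atoms: none
Why: Catalytic hydrogenolysis cleaves the aryl benzyl ether; the 2,3-disubstituted benzofuran and the ester should not be reduced at one atmosphere.

**Compound list**
1 | furan-3-ylmethanol | OCc1ccoc1 | starting material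
2 | trimethyl orthoacetate | COC(C)(OC)OC | starting material
3 | methyl 2-(3-methylidene-2,3-dihydrofuran-2-yl)acetate (racemic) | COC(=O)CC1OC=CC1=C | intermediate
4 | methyl 2-(3-methylfuran-2-yl)acetate | COC(=O)Cc1occc1C | intermediate
5 | 2-(3-methylfuran-2-yl)ethan-1-ol | OCCc1occc1C | intermediate
6 | tert-butyl(dimethyl)[2-(3-methylfuran-2-yl)ethoxy]silane | Cc1ccoc1CCO[Si](C)(C)C(C)(C)C | intermediate
7 | diisopropyl squarate | CC(C)OC1=C(OC(C)C)C(=O)C1=O | starting material
8 | 4-hydroxy-2,3-di(propan-2-yloxy)cyclobut-2-en-1-one (racemic) | CC(C)OC1=C(OC(C)C)C(O)C1=O | intermediate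
9 | 3-(propan-2-yloxy)cyclobut-3-ene-1,2-dione | CC(C)OC1=CC(=O)C1=O | intermediate
10 | {5-[2-(tert-butyldimethylsilyloxy)ethyl]-4-methylfuran-2-yl}lithium | [Li]c1cc(C)c(CCO[Si](C)(C)C(C)(C)C)o1 | intermediate
11 | lithium 1-{5-[2-(tert-butyldimethylsilyloxy)ethyl]-4-methylfuran-2-yl}-4-oxo-2-(propan-2-yloxy)cyclobut-2-en-1-olate (racemic) | [Li]OC1(c2cc(C)c(CCO[Si](C)(C)C(C)(C)C)o2)C(OC(C)C)=CC1=O | intermediate
12 | 4-{5-[2-(tert-butyldimethylsilyloxy)ethyl]-4-methylfuran-2-yl}-4-methoxy-3-(propan-2-yloxy)cyclobut-2-en-1-one (racemic) | COC1(c2cc(C)c(CCO[Si](C)(C)C(C)(C)C)o2)C(OC(C)C)=CC1=O | intermediate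
13 | 1-(benzyloxy)-4-bromobenzene | Brc1ccc(OCc2ccccc2)cc1 | starting material
14 | [4-(benzyloxy)phenyl]lithium | [Li]c1ccc(OCc2ccccc2)cc1 | intermediate
15 | 1-[4-(benzyloxy)phenyl]-4-{5-[2-(tert-butyldimethylsilyloxy)ethyl]-4-methylfuran-2-yl}-4-methoxy-3-(propan-2-yloxy)cyclobut-2-en-1-ol (racemic, mixture of diastereomers) | COC1(c2cc(C)c(CCO[Si](C)(C)C(C)(C)C)o2)C(OC(C)C)=CC1(O)c1ccc(OCc2ccccc2)cc1 | intermediate
16 | 3-[4-(benzyloxy)phenyl]-4-{5-[2-(tert-butyldimethylsilyloxy)ethyl]-4-methylfuran-2-yl}-4-methoxycyclobut-2-en-1-one (racemic) | COC1(c2cc(C)c(CCO[Si](C)(C)C(C)(C)C)o2)C(c2ccc(OCc3ccccc3)cc2)=CC1=O | intermediate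
17 | (3Z)-3-[4-(benzyloxy)phenyl]-4-{5-[2-(tert-butyldimethylsilyloxy)ethyl]-4-methylfuran-2-yl}-4-methoxybuta-1,3-dien-1-one (furyl cis to the ketene) | O=C=C/C(=C(\c1cc(C)c(CCO[Si](C)(C)C(C)(C)C)o1)OC)c1ccc(OCc2ccccc2)cc1 | intermediate
18 | 6-[4-(benzyloxy)phenyl]-2-[2-(tert-butyldimethylsilyloxy)ethyl]-7-methoxy-3-methyl-3aH-1-benzofuran-4-one (racemic) | COC1=C2OC(CCO[Si](C)(C)C(C)(C)C)=C(C)C2C(=O)C=C1c1ccc(OCc2ccccc2)cc1 | intermediate
19 | 6-[4-(benzyloxy)phenyl]-2-[2-(tert-butyldimethylsilyloxy)ethyl]-7-methoxy-3-methyl-1-benzofuran-4-ol | COc1c(-c2ccc(OCc3ccccc3)cc2)cc(O)c2c(C)c(CCO[Si](C)(C)C(C)(C)C)oc12 | intermediate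
20 | {2-[6-(4-(benzyloxy)phenyl)-4,7-dimethoxy-3-methyl-1-benzofuran-2-yl]ethoxy}(tert-butyl)dimethylsilane | COc1cc(-c2ccc(OCc3ccccc3)cc2)c(OC)c2oc(CCO[Si](C)(C)C(C)(C)C)c(C)c12 | intermediate
21 | 2-{6-[4-(benzyloxy)phenyl]-4,7-dimethoxy-3-methyl-1-benzofuran-2-yl}ethan-1-ol | COc1cc(-c2ccc(OCc3ccccc3)cc2)c(OC)c2oc(CCO)c(C)c12 | intermediate
22 | 2-{6-[4-(benzyloxy)phenyl]-4,7-dimethoxy-3-methyl-1-benzofuran-2-yl}acetaldehyde | COc1cc(-c2ccc(OCc3ccccc3)cc2)c(OC)c2oc(CC=O)c(C)c12 | intermediate
23 | 2-{6-[4-(benzyloxy)phenyl]-4,7-dimethoxy-3-methyl-1-benzofuran-2-yl}acetic acid | COc1cc(-c2ccc(OCc3ccccc3)cc2)c(OC)c2oc(CC(=O)O)c(C)c12 | intermediate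
24 | methyl 2-{6-[4-(benzyloxy)phenyl]-4,7-dimethoxy-3-methyl-1-benzofuran-2-yl}acetate | COC(=O)Cc1oc2c(OC)c(-c3ccc(OCc4ccccc4)cc3)cc(OC)c2c1C | intermediate
25 | phenylcandilide B, methyl 2-[6-(4-hydroxyphenyl)-4,7-dimethoxy-3-methyl-1-benzofuran-2-yl]acetate | COC(=O)Cc1oc2c(OC)c(-c3ccc(O)cc3)cc(OC)c2c1C | target

**Step count**
Total: 12 steps. Longest linear sequence: 11 steps (1, 2, 3, 5, 6, 7, 8, 9, 10, 11, 12 from furan-3-ylmethanol).

**Steps most likely to fail**

Step 7. The dienylketene may be consumed by dimerisation or by adventitious nucleophiles faster than it closes onto the furan, or ring opening of this 3-aryl, 2-unsubstituted cyclobutenone may need temperatures at which the electron-rich furan degrades. The fallback moves the ring expansion to the 3-alkoxy series, the best-documented substrate class, and makes the C6–aryl bond afterwards by cross-coupling. It sets out from 12 and comes back at 21. Heating 12 in toluene should give 2-[2-(tert-butyldimethylsilyloxy)ethyl]-7-methoxy-3-methyl-6-(propan-2-yloxy)-1-benzofuran-4-ol F1. MeI/K2CO3 should then give tert-butyl{2-[4,7-dimethoxy-3-methyl-6-(propan-2-yloxy)-1-benzofuran-2-yl]ethoxy}dimethylsilane F2. BCl3 (CH2Cl2, −78 to 0 °C) should cleave the isopropyl aryl ether and the silyl ether to 2-(2-hydroxyethyl)-4,7-dimethoxy-3-methyl-1-benzofuran-6-ol F3. PhNTf2/K2CO3 should triflate only the phenol, giving 2-(2-hydroxyethyl)-4,7-dimethoxy-3-methyl-1-benzofuran-6-yl trifluoromethanesulfonate F4. Suzuki–Miyaura coupling of F4 with [4-(benzyloxy)phenyl]boronic acid (Pd(OAc)2, SPhos, K3PO4, toluene/H2O) should give 21.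

Step 5. The furyllithium may add twice or attack the alkoxy-bearing carbon, and the hindered tertiary lithium alkoxide may be methylated so slowly that it fragments on warming before it is capped. The fallback caps the alkoxide with a silyl group, which is fast at −78 °C, carries the carbinol oxygen unmethylated through the ring expansion and methylates both hydroxyls afterwards. It sets out from lithium alkoxide 11 (formed from 6 and 9 as in step 5) and comes back at 20. TMSCl at −78 °C should give 4-{5-[2-(tert-butyldimethylsilyloxy)ethyl]-4-methylfuran-2-yl}-3-(propan-2-yloxy)-4-(trimethylsilyloxy)cyclobut-2-en-1-one F5. Addition of 14 and work-up with 1 M HCl should transpose the carbonyl and remove the trimethylsilyl group, giving 3-[4-(benzyloxy)phenyl]-4-{5-[2-(tert-butyldimethylsilyloxy)ethyl]-4-methylfuran-2-yl}-4-hydroxycyclobut-2-en-1-one F6. Thermolysis (p-xylene, 135 °C, Ar) should give the hydroquinone 6-[4-(benzyloxy)phenyl]-2-[2-(tert-butyldimethylsilyloxy)ethyl]-3-methyl-1-benzofuran-4,7-diol F7. Double methylation (MeI, K2CO3, acetone, Ar, a little Na2S2O4) should give 20.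

Step 6. The aryllithium may add poorly to the carbonyl flanked by the quaternary carbon, or the cation formed on acidification may be diverted (1,2-shift of the furyl group, opening of the furan, loss of the silyl ether) before water captures it. The fallback avoids both the carbonyl addition and the cation by making the aryl–ring bond through cross-coupling. It sets out from 12 and comes back at 16. Mild aqueous acid (dilute HCl, THF) should hydrolyse the enol ether to 2-{5-[2-(tert-butyldimethylsilyloxy)ethyl]-4-methylfuran-2-yl}-2-methoxycyclobutane-1,3-dione F8, whose two carbonyls are equivalent, so its enol derivative has only one constitution. Tf2O/2,6-lutidine (CH2Cl2, −78 °C) should give the enol triflate 4-{5-[2-(tert-butyldimethylsilyloxy)ethyl]-4-methylfuran-2-yl}-4-methoxy-3-oxocyclobut-1-en-1-yl trifluoromethanesulfonate F9. Suzuki–Miyaura coupling with [4-(benzyloxy)phenyl]boronic acid (Pd(PPh3)4, K3PO4, THF, rt) should give 16.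

**Further compounds**
F1 | step 7 | 2-[2-(tert-butyldimethylsilyloxy)ethyl]-7-methoxy-3-methyl-6-(propan-2-yloxy)-1-benzofuran-4-ol | COc1c(OC(C)C)cc(O)c2c(C)c(CCO[Si](C)(C)C(C)(C)C)oc12
F2 | step 7 | tert-butyl{2-[4,7-dimethoxy-3-methyl-6-(propan-2-yloxy)-1-benzofuran-2-yl]ethoxy}dimethylsilane | COc1cc(OC(C)C)c(OC)c2oc(CCO[Si](C)(C)C(C)(C)C)c(C)c12
F3 | step 7 | 2-(2-hydroxyethyl)-4,7-dimethoxy-3-methyl-1-benzofuran-6-ol | COc1cc(O)c(OC)c2oc(CCO)c(C)c12
F4 | step 7 | 2-(2-hydroxyethyl)-4,7-dimethoxy-3-methyl-1-benzofuran-6-yl trifluoromethanesulfonate | COc1cc(OS(=O)(=O)C(F)(F)F)c(OC)c2oc(CCO)c(C)c12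
F5 | step 5 | 4-{5-[2-(tert-butyldimethylsilyloxy)ethyl]-4-methylfuran-2-yl}-3-(propan-2-yloxy)-4-(trimethylsilyloxy)cyclobut-2-en-1-one (racemic) | C[Si](C)(C)OC1(c2cc(C)c(CCO[Si](C)(C)C(C)(C)C)o2)C(OC(C)C)=CC1=O
F6 | step 5 | 3-[4-(benzyloxy)phenyl]-4-{5-[2-(tert-butyldimethylsilyloxy)ethyl]-4-methylfuran-2-yl}-4-hydroxycyclobut-2-en-1-one (racemic) | O=C1C=C(c2ccc(OCc3ccccc3)cc2)C1(O)c1cc(C)c(CCO[Si](C)(C)C(C)(C)C)o1
F7 | step 5 | 6-[4-(benzyloxy)phenyl]-2-[2-(tert-butyldimethylsilyloxy)ethyl]-3-methyl-1-benzofuran-4,7-diol | Cc1c(CCO[Si](C)(C)C(C)(C)C)oc2c(O)c(-c3ccc(OCc4ccccc4)cc3)cc(O)c12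
F8 | step 6 | 2-{5-[2-(tert-butyldimethylsilyloxy)ethyl]-4-methylfuran-2-yl}-2-methoxycyclobutane-1,3-dione | COC1(c2cc(C)c(CCO[Si](C)(C)C(C)(C)C)o2)C(=O)CC1=O
F9 | step 6 | 4-{5-[2-(tert-butyldimethylsilyloxy)ethyl]-4-methylfuran-2-yl}-4-methoxy-3-oxocyclobut-1-en-1-yl trifluoromethanesulfonate (racemic) | COC1(c2cc(C)c(CCO[Si](C)(C)C(C)(C)C)o2)C(OS(=O)(=O)C(F)(F)F)=CC1=O
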